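**Retrosynthetic overview**
- The target comes from a 9‑hydroxy bis‑epoxide by C9 oxidation and C12/C15 acetylation. Both oxiranes come from one Sharpless epoxidation with D‑(−)‑tartrate (C4=C15 through C5–OH, C7=C11 through C12–OH), after which a Payne shift moves the C4–C15 oxirane to C4–C5 and frees C15–OH.
- The C7=C11 alkene (C12 cis to C8) comes from an intramolecular Horner–Wadsworth–Emmons reaction of a C9 phosphonopropanoate onto a C7 ketone, followed by reduction of the temporary δ‑lactone.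
- The strategy rests on this feature: in the ten‑membered carbocycle the (E)‑C1=C10 alkene and the oxygen‑bearing C5 are linked through C10–C1–C2–C3–C4–C5, so C2=C1–C10–C5(O)–C4=C3 is an oxy‑Cope retron. Disconnecting C2–C3 and reconnecting C5–C10 gives a trans‑1,2‑dialkenylcyclohexanol.
- That cyclohexanol comes from 2‑methylcyclohexane‑1,3‑dione by C10 ethynylation, CBS desymmetrisation (C9–OH), Lindlar reduction, Saegusa dehydrogenation, hemiacetal oxa‑Michael addition (C7–O, bridged acetal) and alkenylcerium addition at C5.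
- Ring order: purchased cyclohexane → auxiliary 1,3‑dioxane bridge → ten‑membered carbocycle by ring expansion → temporary δ‑lactone → the two oxiranes.

Key step: step 8

Remark: locants C1–C15 are those of the target (ring C1H=C10(C14H3), C2, C3, C4 bearing C15, C5, C6, C7, C8, C9; C11 bears C13H3 and C12). The oxygens on C7 and C9 are auxiliary stereocentres, erased in steps 12 and 21; the 9S series is drawn because it is the slow‑reacting partner of D‑(−)‑tartrate in step 18.

**Step 1**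
Reactants: 1 2‑methylcyclohexane‑1,3‑dione; 2 1‑[(trimethylsilyl)ethynyl]‑1,2‑benziodoxol‑3(1H)‑one (TMS‑EBX)
Product: 3 2‑ethynyl‑2‑methylcyclohexane‑1,3‑dione
Conditions: Bu4NF, THF, −78 °C to rt
Reagents that add atoms: none
Why: Fluoride unmasks the ethynylbenziodoxolone and forms the diketone enolate, whose C‑alkynylation (electrophilic alkynylation of a 1,3‑dicarbonyl by an alkynyl iodane) puts C1–C2 on the quaternary C10; the product is achiral.

**Step 2**
Reactants: 3 2‑ethynyl‑2‑methylcyclohexane‑1,3‑dione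
Product: 4 (2S,3S)‑2‑ethynyl‑3‑hydroxy‑2‑methylcyclohexan‑1‑one
Conditions: (R)‑1‑methyl‑3,3‑diphenyltetrahydro‑1H,3H‑pyrrolo[1,2‑c][1,3,2]oxazaborole (CBS catalyst, 30 mol%), catecholborane, toluene/CH2Cl2, −78 °C
Reagents that add atoms: none
Why: Corey–Bakshi–Shibata desymmetrisation: the catalyst treats the quaternary C10 as the large group and sets C9 as S, and hydride should enter anti to the ethynyl group, which prefers the axial site on C10, so OH ends cis to ethynyl; the minor trans isomer is removed by chromatography.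

**Step 3**
Reactants: 4 (2S,3S)‑2‑ethynyl‑3‑hydroxy‑2‑methylcyclohexan‑1‑one
Product: 5 (2S,3S)‑2‑ethenyl‑3‑hydroxy‑2‑methylcyclohexan‑1‑one
Conditions: H2 (1 atm), Pd/CaCO3 poisoned with Pb(OAc)2 (Lindlar catalyst), quinoline, EtOAc, rt
Reagents that add atoms: none
Why: Lindlar semihydrogenation stops at the alkene and leaves the ketone and both stereocentres untouched.

**Step 4**
Reactants: 5 (2S,3S)‑2‑ethenyl‑3‑hydroxy‑2‑methylcyclohexan‑1‑one
Product: 8 (5S,6S)‑6‑ethenyl‑5‑hydroxy‑6‑methylcyclohex‑2‑en‑1‑one, via bis(trimethylsilyl) dienyl ether 6 (not isolated), via enone trimethylsilyl ether 7 (not isolated)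
Conditions: TMSOTf, Et3N, CH2Cl2, 0 °C; Pd(OAc)2 (1.05 equiv), MeCN, rt; citric acid, MeOH, rt
Reagents that add atoms: none
Why: Saegusa–Ito dehydrogenation: silylation gives the only possible enol ether (towards C6, since C10 is quaternary), Pd(OAc)2 turns it into the C6=C7 enone, and mild methanolysis frees the C9 hydroxyl.

**Step 5**
Reactants: 8 (5S,6S)‑6‑ethenyl‑5‑hydroxy‑6‑methylcyclohex‑2‑en‑1‑one
Product: 9 6‑ethenyl‑3‑(4‑methoxyphenyl)‑6‑methyl‑2,4‑dioxabicyclo[3.3.1]nonan‑7‑one (aryl equatorial on the dioxane; vinyl equatorial and cis to the ring oxygens; methyl axial)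
Conditions: 4‑MeOC6H4CHO (3 equiv), KOtBu (10 mol% portions), THF, 0 °C
Reagents that add atoms: 4‑methoxybenzaldehyde, COc1ccc(C=O)cc1
Why: Base‑catalysed hemiacetal formation followed by intramolecular oxa‑Michael addition (the syn‑1,3‑diol acetal synthesis) delivers oxygen to C7 from the C9 hemiacetal alkoxide, so C7–O is necessarily cis to C9–O, and reversibility places the aryl group equatorial.

**Step 6**
Reactants: 10 2,3‑dibromoprop‑1‑ene
Product: 11 2‑bromo‑N,N‑dimethylprop‑2‑en‑1‑amine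
Conditions: Me2NH (2 M in THF, 2.5 equiv), Et2O, 0 °C to rt
Reagents that add atoms: dimethylamine, CNC
Why: SN2 displacement of the allylic bromide by the amine; the vinylic bromide is inert.

**Step 7**
Reactants: 11 2‑bromo‑N,N‑dimethylprop‑2‑en‑1‑amine; 9 bridged acetal ketone
Product: 14 7‑[3‑(dimethylamino)prop‑1‑en‑2‑yl]‑6‑ethenyl‑3‑(4‑methoxyphenyl)‑6‑methyl‑2,4‑dioxabicyclo[3.3.1]nonan‑7‑ol (hydroxyl endo; the two alkenyl groups equatorial and trans), via 3‑(dimethylamino)prop‑1‑en‑2‑yllithium 12 (not isolated), via alkenylcerium dichloride 13 (not isolated)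
Conditions: t‑BuLi (2 equiv), THF, −78 °C; CeCl3, −78 °C; then 9, −78 °C; aq NH4Cl
Reagents that add atoms: none
Why: Bromine–lithium exchange and transmetalation give a weakly basic alkenylcerium reagent that adds 1,2 to the hindered, enolisable ketone; the acetal bridge closes the endo face, so attack is exo and the new alkenyl group ends equatorial and trans to the equatorial C10 vinyl group.

**Step 8**
Reactants: 14 trans‑1,2‑dialkenyl bicyclic carbinol
Product: 19 (1(10)E,9S)‑7,9‑O‑(4‑methoxybenzylidene)‑7,9‑dihydroxy‑10‑methyl‑4‑methylidenecyclodec‑1(10)‑en‑5‑one, via potassium alkoxide 15 (not isolated), via potassium enolate 16 (not isolated), via Mannich base 17 (not isolated), via trimethylammonium iodide 18 (not isolated)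
Conditions: KH, 18‑crown‑6, THF, 0 °C to rt; AcOH (1.2 equiv), −78 °C; MeI (excess), rt; sat. aq NaHCO3, rt
Reagents that add atoms: none
Why: The potassium alkoxide 15 undergoes the anionic oxy‑Cope [3,3] shift through C2=C1–C10–C5–C4=C3, forming C2–C3 and cleaving C5–C10 to give the ten‑membered enolate 16; enolate formation makes it irreversible, and the acetal oxygens on C7 and C9 leave no carbonyl for a retro‑aldol. The closest known reaction type is the alkoxide‑accelerated oxy‑Cope ring expansion of trans‑1,2‑dialkenylcyclohexanols to (E)‑cyclodec‑5‑enones. The ten‑membered ring closes by ring expansion of the six‑membered ring through a chair‑like transition state that is trans‑fused to the cyclohexane chair held by the acetal bridge. No stereocentre is made, since C5 and C10 become trigonal. The selectivity needed is E geometry at C1=C10: with both alkenyl groups equatorial and trans, the ring carbon C9 is equatorial on C10 in that chair and ends trans to C2, while the axial C14 methyl ends cis. Protonation gives Mannich base 17, N‑methylation gives 18, and hydrogencarbonate triggers E1cB loss of trimethylamine to the C4=C15 methylene ketone, so that no strong base meets the C6 hydrogens beta to the C7 acetal oxygen.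

**Step 9**
Reactants: 19 ten‑membered methylene ketone
Product: 20 (1(10)E,5R,9S)‑7,9‑O‑(4‑methoxybenzylidene)‑10‑methyl‑4‑methylidenecyclodec‑1(10)‑ene‑5,7,9‑triol (5‑OH free)
Conditions: (S)‑1‑methyl‑3,3‑diphenyltetrahydro‑1H,3H‑pyrrolo[1,2‑c][1,3,2]oxazaborole (CBS catalyst, 20 mol%), catecholborane, toluene, −78 °C
Reagents that add atoms: none
Why: Corey–Bakshi–Shibata reduction with the alpha‑branched alkenyl carbon C4 as the large group should give the 5R allylic alcohol under catalyst control; catecholborane at low temperature avoids hydroboration, and any 5S diastereomer is separable.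

**Step 10**
Reactants: 20 5R allylic alcohol
Product: 21 5‑O‑tert‑butyldimethylsilyl ether of 20
Conditions: TBSCl, imidazole, DMF, rt
Reagents that add atoms: tert‑butyldimethylsilyl chloride, CC(C)(C)[Si](C)(C)Cl
Why: Standard silylation of the secondary allylic alcohol; chloride/imidazole conditions spare the aryl acetal.

**Step 11**
Reactants: 21 silyl ether acetal
Product: 22 (1(10)E,5R,9S)‑5‑(tert‑butyldimethylsilyloxy)‑9‑(4‑methoxybenzyloxy)‑10‑methyl‑4‑methylidenecyclodec‑1(10)‑en‑7‑ol (7‑OH cis to O9)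
Conditions: iBu2AlH (4 equiv), CH2Cl2, −78 to 0 °C
Reagents that add atoms: none
Why: Reductive opening of the 4‑methoxybenzylidene acetal: iBu2AlH should coordinate the less hindered O7, cleave the acetal C–O7 bond and leave the 4‑methoxybenzyl group on O9, which is flanked by the fully substituted C10.

**Step 12**
Reactants: 22 C7 alcohol
Product: 23 (1(10)E,5R,9S)‑5‑(tert‑butyldimethylsilyloxy)‑9‑(4‑methoxybenzyloxy)‑10‑methyl‑4‑methylidenecyclodec‑1(10)‑en‑7‑one
Conditions: Dess–Martin periodinane, CH2Cl2, rt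
Reagents that add atoms: none
Why: Dess–Martin oxidation of the only free hydroxyl gives the C7 ketone under neutral conditions.

**Step 13**
Reactants: 23 C7 ketone
Product: 24 (1(10)E,5R,9S)‑5‑(tert‑butyldimethylsilyloxy)‑9‑hydroxy‑10‑methyl‑4‑methylidenecyclodec‑1(10)‑en‑7‑one
Conditions: DDQ, CH2Cl2/pH 7 buffer, 0 °C
Reagents that add atoms: none
Why: Oxidative cleavage of the 4‑methoxybenzyl ether with DDQ frees the C9 hydroxyl without the acid or base that the beta‑hydroxy ketone would not tolerate.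

**Step 14**
Reactants: 24 beta‑hydroxy ketone; 25 2‑(diethoxyphosphoryl)propanoic acid
Product: 26 9‑O‑[2‑(diethoxyphosphoryl)propanoyl] ester of 24 (C11 epimers)
Conditions: DCC, DMAP (5 mol%), CH2Cl2, 0 °C to rt
Reagents that add atoms: none
Why: Steglich esterification tethers the C11–C13 phosphonate unit to O9; the configuration at C11 is lost in the next step.

**Step 15**
Reactants: 26 phosphonate ester
Product: 27 (1(10)E,5R,9S)‑5‑(tert‑butyldimethylsilyloxy)germacra‑1(10),4(15),7(11)‑trien‑12,9‑olide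
Conditions: LiCl, DBU, MeCN, rt
Reagents that add atoms: none
Why: Intramolecular Horner–Wadsworth–Emmons olefination under Masamune–Roush conditions (the lithium‑chelated phosphonate is deprotonated far more readily than C8–H) closes the six‑membered lactone, which forces C12 cis to C8 on the new tetrasubstituted C7=C11 alkene.

**Step 16**
Reactants: 27 unsaturated δ‑lactone
Product: 28 (1(10)E,5R,9S)‑5‑(tert‑butyldimethylsilyloxy)germacra‑1(10),4(15),7(11)‑triene‑9,12‑diol (C12 cis to C8)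
Conditions: iBu2AlH (4 equiv), CH2Cl2, −78 to −20 °C
Reagents that add atoms: none
Why: 1,2‑Reduction of the unsaturated lactone with iBu2AlH gives the allylic diol and keeps the alkene geometry fixed by the ring.

**Step 17**
Reactants: 28 silyl ether diol
Product: 29 (1(10)E,5R,9S)‑germacra‑1(10),4(15),7(11)‑triene‑5,9,12‑triol
Conditions: Bu4NF, THF, 0 °C to rt
Reagents that add atoms: none
Why: Fluoride cleaves the silyl ether and frees the C5 allylic alcohol.

**Step 18**
Reactants: 29 triol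
Product: 30 (1(10)E,4S,5R,9S,11R)‑4,15:7,11‑diepoxygermacr‑1(10)‑ene‑5,9,12‑triol (7,11‑oxirane in the configuration of the target)
Conditions: Ti(OiPr)4 (20 mol%), D‑(−)‑diisopropyl tartrate (24 mol%), t‑BuOOH (2.2 equiv), 4 Å MS, CH2Cl2, −20 °C
Reagents that add atoms: tert‑butyl hydroperoxide, CC(C)(C)OO
Why: Sharpless asymmetric epoxidation: with D‑(−)‑tartrate the 5R carbinol is the fast‑reacting partner and gives the erythro C4–C15 oxirane (4S), the primary C12 alcohol directs oxygen to the C7=C11 face that gives the target configuration (11R), and the 9S carbinol is the slow‑reacting antipode, so C1=C10 should survive.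

**Step 19**
Reactants: 30 bis‑epoxy triol
Product: 31 (1(10)E,4R,5R,9S,11R)‑4,5:7,11‑diepoxygermacr‑1(10)‑ene‑9,12,15‑triol
Conditions: KOtBu (0.2 equiv), t‑BuOH/THF, 0 °C to rt
Reagents that add atoms: none
Why: Payne rearrangement: the C5 alkoxide opens the C4–C15 oxirane at C4 with inversion (3‑exo‑tet), giving the more substituted, cis‑fused 4R,5R oxirane (C3 and C6 cis) and the primary C15 alkoxide, the favoured side of the equilibrium; the 7,11‑oxirane is already the favoured isomer of its own pair and stays.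

**Step 20**
Reactants: 31 triol
Product: 32 (1(10)E,4R,5R,9S,11R)‑12,15‑diacetoxy‑4,5:7,11‑diepoxygermacr‑1(10)‑en‑9‑ol
Conditions: Ac2O (2.5 equiv), pyridine, CH2Cl2, 0 °C
Reagents that add atoms: acetic anhydride, CC(=O)OC(C)=O
Why: Acetylation discriminates the two primary alcohols from the secondary allylic C9 alcohol, which is flanked by the fully substituted C10.

**Step 21**
Reactants: 32 diacetate alcohol
Product: 33 CNP0185847.3, (1(10)E,4R,5R,7S,11R)‑12,15‑diacetoxy‑4,5:7,11‑diepoxygermacr‑1(10)‑en‑9‑one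
Conditions: Dess–Martin periodinane, NaHCO3, CH2Cl2, 0 °C
Reagents that add atoms: none
Why: Buffered Dess–Martin oxidation of the allylic alcohol gives the C9 enone without base, which the beta,gamma‑epoxy ketone of the target would not survive.

**Compound list**
1 | 2‑methylcyclohexane‑1,3‑dione | CC1C(=O)CCCC1=O | starting material
2 | 1‑[(trimethylsilyl)ethynyl]‑1,2‑benziodoxol‑3(1H)‑one (TMS‑EBX) | C[Si](C)(C)C#CI1OC(=O)c2ccccc12 | starting material
3 | 2‑ethynyl‑2‑methylcyclohexane‑1,3‑dione | CC1(C#C)C(=O)CCCC1=O | intermediate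
4 | (2S,3S)‑2‑ethynyl‑3‑hydroxy‑2‑methylcyclohexan‑1‑one (OH cis to ethynyl) | O=C1CCC[C@H](O)[C@]1(C)C#C | intermediate
5 | (2S,3S)‑2‑ethenyl‑3‑hydroxy‑2‑methylcyclohexan‑1‑one | O=C1CCC[C@H](O)[C@]1(C)C=C | intermediate
6 | bis(trimethylsilyl) derivative of 5 (C5=C6 silyl enol ether, C9 silyl ether) | C[Si](C)(C)OC1=CCC[C@H](O[Si](C)(C)C)[C@]1(C)C=C | intermediate (not isolated)
7 | (5S,6S)‑6‑ethenyl‑6‑methyl‑5‑(trimethylsilyloxy)cyclohex‑2‑en‑1‑one | O=C1C=CC[C@H](O[Si](C)(C)C)[C@]1(C)C=C | intermediate (not isolated)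
8 | (5S,6S)‑6‑ethenyl‑5‑hydroxy‑6‑methylcyclohex‑2‑en‑1‑one | O=C1C=CC[C@H](O)[C@]1(C)C=C | intermediate
9 | 6‑ethenyl‑3‑(4‑methoxyphenyl)‑6‑methyl‑2,4‑dioxabicyclo[3.3.1]nonan‑7‑one (aryl equatorial; vinyl cis to the ring oxygens; methyl axial) | O=C1C[C@H]2C[C@H](O[C@H](c3ccc(OC)cc3)O2)[C@]1(C)C=C | intermediate
10 | 2,3‑dibromoprop‑1‑ene | C=C(Br)CBr | starting material
11 | 2‑bromo‑N,N‑dimethylprop‑2‑en‑1‑amine | C=C(Br)CN(C)C | intermediate
12 | [3‑(dimethylamino)prop‑1‑en‑2‑yl]lithium | [Li]C(=C)CN(C)C | intermediate (not isolated)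
13 | dichloro[3‑(dimethylamino)prop‑1‑en‑2‑yl]cerium | C=C(CN(C)C)[Ce](Cl)Cl | intermediate (not isolated)
14 | 7‑[3‑(dimethylamino)prop‑1‑en‑2‑yl]‑6‑ethenyl‑3‑(4‑methoxyphenyl)‑6‑methyl‑2,4‑dioxabicyclo[3.3.1]nonan‑7‑ol (OH endo; alkenyl groups trans) | C=C(CN(C)C)[C@@]1(O)C[C@H]2C[C@H](O[C@H](c3ccc(OC)cc3)O2)[C@]1(C)C=C | intermediate (key‑step precursor)
15 | potassium alkoxide of 14 | C=C(CN(C)C)[C@@]1([O-])C[C@H]2C[C@H](O[C@H](c3ccc(OC)cc3)O2)[C@]1(C)C=C.[K+] | intermediate (not isolated)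
16 | potassium C4=C5 enolate of the ten‑membered amino ketone (1(10)E) | CN(C)C/C1=C(/[O-])C[C@H]2C[C@H](O[C@H](c3ccc(OC)cc3)O2)/C(C)=C/CC1.[K+] | intermediate (not isolated)
17 | ten‑membered Mannich base, 4‑[(dimethylamino)methyl] ketone (C4 epimers) | CN(C)CC1CC/C=C(\C)[C@@H]2C[C@H](CC1=O)O[C@@H](c3ccc(OC)cc3)O2 | intermediate (not isolated)
18 | trimethylammonium iodide of 17 (C4 epimers) | C[N+](C)(C)CC1CC/C=C(\C)[C@@H]2C[C@H](CC1=O)O[C@@H](c3ccc(OC)cc3)O2.[I-] | intermediate (not isolated)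
19 | (1(10)E,9S)‑7,9‑O‑(4‑methoxybenzylidene)‑7,9‑dihydroxy‑10‑methyl‑4‑methylidenecyclodec‑1(10)‑en‑5‑one | C=C1CC/C=C(\C)[C@@H]2C[C@H](CC1=O)O[C@@H](c3ccc(OC)cc3)O2 | intermediate (key‑step product)
20 | (5R,9S) allylic alcohol from 19 | C=C1CC/C=C(\C)[C@@H]2C[C@H](C[C@H]1O)O[C@@H](c3ccc(OC)cc3)O2 | intermediate
21 | 5‑O‑tert‑butyldimethylsilyl ether of 20 | C=C1CC/C=C(\C)[C@@H]2C[C@H](C[C@H]1O[Si](C)(C)C(C)(C)C)O[C@@H](c3ccc(OC)cc3)O2 | intermediate
22 | (5R,9S)‑5‑silyloxy‑9‑(4‑methoxybenzyloxy)‑10‑methyl‑4‑methylidenecyclodec‑1(10)‑en‑7‑ol (7‑OH cis to O9) | C=C1CC/C=C(\C)[C@@H](OCc2ccc(OC)cc2)C[C@@H](O)C[C@H]1O[Si](C)(C)C(C)(C)C | intermediate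
23 | corresponding 7‑one | C=C1CC/C=C(\C)[C@@H](OCc2ccc(OC)cc2)CC(=O)C[C@H]1O[Si](C)(C)C(C)(C)C | intermediate
24 | (5R,9S)‑5‑silyloxy‑9‑hydroxy‑10‑methyl‑4‑methylidenecyclodec‑1(10)‑en‑7‑one | C=C1CC/C=C(\C)[C@@H](O)CC(=O)C[C@H]1O[Si](C)(C)C(C)(C)C | intermediate
25 | 2‑(diethoxyphosphoryl)propanoic acid | CCOP(=O)(OCC)C(C)C(=O)O | starting material
26 | 9‑O‑[2‑(diethoxyphosphoryl)propanoyl] ester of 24 (C11 epimers) | C=C1CC/C=C(\C)[C@@H](OC(=O)C(C)P(=O)(OCC)OCC)CC(=O)C[C@H]1O[Si](C)(C)C(C)(C)C | intermediate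
27 | (1(10)E,5R,9S)‑5‑(tert‑butyldimethylsilyloxy)germacra‑1(10),4(15),7(11)‑trien‑12,9‑olide | C=C1CC/C=C(\C)[C@@H]2CC(C[C@H]1O[Si](C)(C)C(C)(C)C)=C(C)C(=O)O2 | intermediate
28 | (1(10)E,5R,9S)‑5‑(tert‑butyldimethylsilyloxy)germacra‑1(10),4(15),7(11)‑triene‑9,12‑diol (C12 cis to C8) | C=C1CC/C=C(\C)[C@@H](O)C/C(C[C@H]1O[Si](C)(C)C(C)(C)C)=C(/C)CO | intermediate
29 | (1(10)E,5R,9S)‑germacra‑1(10),4(15),7(11)‑triene‑5,9,12‑triol | C=C1CC/C=C(\C)[C@@H](O)C/C(C[C@H]1O)=C(/C)CO | intermediate
30 | (1(10)E,4S,5R,9S,11R)‑4,15:7,11‑diepoxygermacr‑1(10)‑ene‑5,9,12‑triol | O[C@@H]1C[C@]2(O[C@]2(C)CO)C[C@H](O)/C(C)=C/CC[C@]13CO3 | intermediate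
31 | (1(10)E,4R,5R,9S,11R)‑4,5:7,11‑diepoxygermacr‑1(10)‑ene‑9,12,15‑triol | OC[C@]12CC/C=C(\C)[C@@H](O)C[C@]3(C[C@H]1O2)O[C@]3(C)CO | intermediate
32 | (1(10)E,4R,5R,9S,11R)‑12,15‑diacetoxy‑4,5:7,11‑diepoxygermacr‑1(10)‑en‑9‑ol | CC(=O)OC[C@]12CC/C=C(\C)[C@@H](O)C[C@]3(C[C@H]1O2)O[C@]3(C)COC(C)=O | intermediate
33 | CNP0185847.3, (1(10)E,4R,5R,7S,11R)‑12,15‑diacetoxy‑4,5:7,11‑diepoxygermacr‑1(10)‑en‑9‑one | CC(=O)OC[C@]12CC/C=C(\C)C(=O)C[C@]3(C[C@H]1O2)O[C@]3(C)COC(C)=O | target

**Step count and risks**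
Total: 21 steps. Longest linear sequence: 20 steps (steps 1–5 and 7–21; step 6 is a one‑step side branch).

The three steps most likely to fail:

Step 18. Chemoselectivity among three allylic alcohols may be lost: the C9 carbinol may still deliver oxygen to C1=C10, or the tetrasubstituted C7=C11 may react too slowly. The fallback takes C9 out of play; it sets out from diol 28 and returns at 32.
- TBSCl/imidazole at −20 °C should silylate only the primary C12 hydroxyl, giving the bis‑silyl ether F1.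
- 4‑Methoxybenzyl trichloroacetimidate with catalytic La(OTf)3 caps the C9 hydroxyl, giving the C9 4‑methoxybenzyl ether F2.
- Bu4NF frees C5–OH and C12–OH, giving the diol F3.
- The Sharpless conditions of step 18 now meet only the two alcohols that should react and give the bis‑epoxide F4.
- The Payne shift of step 19 gives the 4,5‑epoxy diol F5, and acetylation gives the diacetate F6.
- DDQ in buffered CH2Cl2 removes the 4‑methoxybenzyl group and gives 32.

Step 15. Base may remove a C8 hydrogen and expel the C9 acyloxy group (E1cB) faster than the slow olefination to a tetrasubstituted alkene. The fallback forms the C7–C11 bond without base; it sets out from 24 and returns at 27.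
- 2‑Bromopropanoyl bromide and pyridine give the bromo ester F7.
- SmI2 in THF at −78 °C effects an intramolecular Reformatsky addition to the C7 ketone and gives the beta‑hydroxy δ‑lactone F8.
- Dehydration (SOCl2, pyridine, then DBU to bring the alkene into conjugation with the lactone carbonyl) gives 27.

Step 8. The sigmatropic shift of the crowded, fully substituted bridged alkoxide may be slow enough for base‑induced opening of the acetal at C6/C7 to compete, or the quaternisation and elimination may stay incomplete. The fallback uses a smaller alkenyl group and brings C15 in after the ring expansion; it sets out from ketone 9 and returns at 17.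
- CH2=CHMgBr with CeCl3 adds from the exo face and gives the trans‑1,2‑divinyl carbinol F9.
- KH and 18‑crown‑6 give the ten‑membered potassium enolate F10.
- Dimethyl(methylidene)ammonium iodide added to the same flask aminomethylates the enolate at C4 and gives Mannich base 17, which continues inside step 8 (MeI, then NaHCO3) to 19.

Further compounds
F1 | step 18 | (5R,9S)‑5,12‑bis(tert‑butyldimethylsilyloxy)germacra‑1(10),4(15),7(11)‑trien‑9‑ol | C=C1CC/C=C(\C)[C@@H](O)C/C(C[C@H]1O[Si](C)(C)C(C)(C)C)=C(/C)CO[Si](C)(C)C(C)(C)C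
F2 | step 18 | 9‑O‑(4‑methoxybenzyl) ether of F1 | C=C1CC/C=C(\C)[C@@H](OCc2ccc(OC)cc2)C/C(C[C@H]1O[Si](C)(C)C(C)(C)C)=C(/C)CO[Si](C)(C)C(C)(C)C
F3 | step 18 | (5R,9S)‑9‑(4‑methoxybenzyloxy)germacra‑1(10),4(15),7(11)‑triene‑5,12‑diol | C=C1CC/C=C(\C)[C@@H](OCc2ccc(OC)cc2)C/C(C[C@H]1O)=C(/C)CO
F4 | step 18 | (4S,5R,9S,11R)‑4,15:7,11‑diepoxy‑9‑(4‑methoxybenzyloxy)germacr‑1(10)‑ene‑5,12‑diol | O[C@@H]1C[C@]2(O[C@]2(C)CO)C[C@H](OCc4ccc(OC)cc4)/C(C)=C/CC[C@]13CO3
F5 | step 18 | (4R,5R,9S,11R)‑4,5:7,11‑diepoxy‑9‑(4‑methoxybenzyloxy)germacr‑1(10)‑ene‑12,15‑diol | OC[C@]12CC/C=C(\C)[C@@H](OCc4ccc(OC)cc4)C[C@]3(C[C@H]1O2)O[C@]3(C)CO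
F6 | step 18 | 12,15‑diacetate of F5 | CC(=O)OC[C@]12CC/C=C(\C)[C@@H](OCc4ccc(OC)cc4)C[C@]3(C[C@H]1O2)O[C@]3(C)COC(C)=O
F7 | step 15 | 9‑O‑(2‑bromopropanoyl) ester of 24 (epimers at the bromo carbon) | C=C1CC/C=C(\C)[C@@H](OC(=O)C(C)Br)CC(=O)C[C@H]1O[Si](C)(C)C(C)(C)C
F8 | step 15 | 7‑hydroxy‑7,11‑dihydro derivative of lactone 27 (C7 and C11 not defined) | C=C1CC/C=C(\C)[C@@H]2CC(O)(C[C@H]1O[Si](C)(C)C(C)(C)C)C(C)C(=O)O2
F9 | step 8 | 6,7‑diethenyl‑3‑(4‑methoxyphenyl)‑6‑methyl‑2,4‑dioxabicyclo[3.3.1]nonan‑7‑ol (OH endo; vinyl groups trans) | C=C[C@@]1(O)C[C@H]2C[C@H](O[C@H](c3ccc(OC)cc3)O2)[C@]1(C)C=C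
F10 | step 8 | potassium C4=C5 enolate of the ten‑membered ketone lacking C15 | [O-]C1=CCC/C=C(\C)[C@@H]2C[C@H](C1)O[C@@H](c3ccc(OC)cc3)O2.[K+]
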